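**Working atom numbering.** Ring: C1 (carries the exocyclic CH2), C2, C3, C4=C5 (C5 carries CH3), C6, C7, C8 (carries the side chain), C9 (carries the ester, carbonyl carbon C10). Side chain: Ca (bonded to C8, carries CH2O), Cb, Cc, Cd, then the carbinol carbon. In the systematic names of the ring esters, locant 1 is C9, locant 2 is C8 and locant 9 is C1. Compound numbers 1–34 are those of the compound list.

## Analysis of the target

The target 34 is a monocyclic nine-membered carbocycle with an E trisubstituted alkene C4=C5 in the ring, an exocyclic methylene on C1 and two adjacent stereocentres, C8 (S) and C9 (R). The dienyl side chain on C8 and the methyl ester on C9 are trans. The side chain is a diene in which CH2OAc on Ca is cis to Cc (so C8 is trans to Cc, descriptor Z), Cc=Cd is E, and the chain ends in a tertiary allylic alcohol. The C9 hydrogen is α to the ester and allylic to the C1 methylene, so base can epimerise C9 or move the alkene into conjugation. The dienyl carbinol ionises with acid, and a free primary hydroxyl on Ca can lactonise onto C10. The E-cyclononene is strained and planar-chiral with a low flipping barrier, and any (Z,E)-cyclonona-1,5-diene met on the way can contract thermally by a Cope shift. The synthesis is hard because a medium ring with an E alkene resists end-to-end closure and because two contiguous stereocentres sit on a flexible ring with no ring fusion to relay stereochemistry. The strategy rests on one feature: if a bond is drawn between C5 and C9, atoms C5–C6–C7–C8–C9 form a cyclopentane and C2=C1–C9–C5–C4=C3 becomes a hexa-1,5-diene. The ring is therefore the [3,3] product of a 1,2-dialkenylcyclopentan-1-ol with its oxygen on C9, and that oxygen is later exchanged for C10.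

## Retrosynthetic reasoning

**34 to 32 (functional groups).** The acetate is removed to give diol 33, in which the primary and the tertiary hydroxyl differentiate themselves on acylation. Both oxygens are then masked as silyl ethers in 32. This makes the side chain compatible with organometallic chemistry, and the forward unmasking needs only buffered fluoride, which spares C9 and the dienyl carbinol.

**32 to 18 and 27 (C8–Ca).** The only bond joining ring and side chain is cut. C8 is β to the ester, so the bond can be made by 1,4-addition of the dienyl nucleophile derived from iodide 27 to the C8=C9 enoate 18. This is the convergent cut: two fragments of similar size, and both stereocentres arise at the union. The forward reaction must choose the C8 face (chiral ligand on copper) and then fix C9; the protonation gives the epimer mixture 31 and equilibration gives the trans ester 32.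

**27 to 19 and 23 (side chain).** In 27 the iodine is trans to Cc, which is the result of a syn addition of hydrogen and metal across the alkyne of enynol 24 with the metal next to CH2OH. Iodination then gives 26, which is silylated to 27. Enynol 24 is cut at the sp–sp2 bond into the E iodide 22 and alkyne 23. Iodide 22 comes from 19 through silyl ether 20 and a syn hydrometalation.

**18 to 12 (ring functional groups).** The C8=C9 bond of 18 is traced to dehydrogenation of the saturated ester 15. The exocyclic methylene and the C9 hydrogen of 15 come together from the allylsilane of 13 by fluoride-induced desilylation with protonation at C9. Ester 13 comes from enol triflate 12 by alkoxycarbonylation, which is where C10 enters. The oxygen on C9 in 12 is exactly what the ring-forming step delivers.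

**12 to 9 (key disconnection).** C2–C3 is cut and C5–C9 is reconnected. The nine-membered ring becomes the cyclopentanol 9, whose alkoxide gives the C9 enolate by an anionic oxy-Cope shift; the enolate is trapped on oxygen. No medium ring has to be closed, the E alkene is set by the transition state, and the enolate regiochemistry follows from the mechanism.

**9 to 1, 3 and 6.** The carbinol carbon is cut from its alkenyl group: ketone 5 plus the organometallic from bromide 6. Ketone 5 is cut at the quaternary carbon into the regiodefined enol ether 2 and vinyl bromide 3; 2 comes from ketone 1.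

## Alternatives that were turned down

**Alternative 1:** Disconnection at C1–C2. The open-chain iodo aldehyde A1 (C1 as a 1-iodoethenyl group, C2 as an aldehyde) would be treated with CrCl2 and catalytic NiCl2. The vinylchromium species adds to the aldehyde and closes the ring to the C2 carbinol A2.
- For: the E alkene, both stereocentres and the whole side chain are built by acyclic chemistry before the ring exists, and the coupling tolerates esters and silyl ethers. On stereocontrol this plan is stronger than the chosen one.
- Against: it is a direct nine-membered closure with an E trisubstituted alkene in the tether, so transannular strain is felt in the transition state, and high dilution and a large excess of chromium salt are needed. The C2 hydroxyl of A2 is not in the target and must be removed from an allylic position next to the methylene, with the risk of allylic transposition. C9 in A1 sits between the ester and the iodoalkene and is epimerisable through a long linear sequence.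
- Comparison: the chosen route offers a ring made by expansion in four steps, with no surplus oxygen and no cyclisation entropy to pay.

**Alternative 2:** Disconnection at C8–C9. The 13-membered allylic lactone A3 (acyl part C10, C9, C1 to C8; alkoxy carbon Cb) would be converted into its silyl ketene acetal. The [3,3] shift forms C8–C9, moves the alkene to Ca=Cb and contracts the ring to the acid A4.
- For: a 13-membered lactonisation is easier than a nine-membered closure, and both stereocentres and the side-chain alkene geometry come from one carbinol stereocentre in a single pericyclic step. That is stronger than the chosen route, where the two centres are set late and separately.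
- Against: the configuration at C8 and C9 depends on the ketene acetal geometry and on a chair or boat course inside a macrocycle that already holds an E alkene, and neither can be predicted. The lactonising alcohol is a secondary dienylic carbinol that ionises easily. Enolisation must also avoid the allylic C1 methylene side, and A3 needs a long synthesis with a stereodefined trisubstituted C8=Ca alkene.
- Comparison: the pericyclic step of the chosen route has only alkene geometry to control, and its precursor is three steps from a commercial ketone.

**Alternative 3:** Disconnection at C5–C6. In triene A5 the vinyl group on C8 would be hydroborated with 9-BBN, and PdCl2(dppf) with base would couple the alkylborane with the E iodide at C5 to give the nine-membered diene ester A6.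
- For: the E geometry is carried by the iodide with retention, and the side chain and C8 are already in place, so no late asymmetric conjugate addition is needed. On this point it is stronger than the chosen route.
- Against: hydroboration must select the monosubstituted vinyl group over the side-chain diene. The ring is still closed end to end under high dilution. The C8 hydrogen of A5 and A6 is triply allylic and exposed to base and to palladium hydride migration. A5 needs a stereodefined tetrasubstituted enoate carrying CH2SiMe3. C9 is still set at the end by protodesilylation next to the side chain, where kinetic protonation is expected to give the cis ester.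
- Comparison: the chosen route reaches the ring in far fewer steps and leaves no ring closure to optimise; it pays for this with the late installation of C8.

Key step: step 4

Assumption (chemistry): Tol-BINAP is written for step 13 on the premise that one of its enantiomers delivers the 8S adduct with useful induction on this ring; the trans ester 32 is taken to be the more stable C9 epimer.

## Route

Step 1
Reactants: 1 2-methylcyclopentan-1-one
Product: 2 trimethyl[(2-methylcyclopent-1-en-1-yl)oxy]silane
Conditions: TMSCl, Et3N, DMF, 130 °C; fractional distillation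
Reagents that add atoms: chlorotrimethylsilane, C[Si](C)(C)Cl
Why: Silylation under equilibrating conditions (thermodynamic silyl enol ether formation) favours the tetrasubstituted enol ether; the minor regioisomer is removed by distillation so that the enolate of step 2 is regiodefined.

Step 2
Reactants: 2 trimethyl[(2-methylcyclopent-1-en-1-yl)oxy]silane; 3 bromoethene (vinyl bromide)
Product: 5 rac-2-ethenyl-2-methylcyclopentan-1-one, via lithium enolate 4 (not isolated)
Conditions: MeLi, THF, 0 °C; then 3, Pd2(dba)3 (cat.), P(t-Bu)3, THF/toluene, rt
Reagents that add atoms: none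
Why: MeLi cleaves the Si–O bond and releases the tetrasubstituted lithium enolate regiospecifically; palladium-catalysed α-vinylation of a ketone enolate (oxidative addition of vinyl bromide to zerovalent palladium, transmetalation, reductive elimination) then forms the quaternary carbon. The product has no hydrogen on that carbon, so it can neither react there again nor conjugate.

Step 3
Reactants: 5 rac-2-ethenyl-2-methylcyclopentan-1-one; 6 (2-bromoprop-2-en-1-yl)trimethylsilane
Product: 9 rac-(1S,2R)-2-ethenyl-2-methyl-1-[3-(trimethylsilyl)prop-1-en-2-yl]cyclopentan-1-ol (the two alkenyl groups cis), via alkenyllithium 7 (not isolated), via alkenylcerium dichloride 8 (not isolated)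
Conditions: 6, t-BuLi (2 equiv), Et2O, −78 °C; CeCl3, THF, −78 °C; then 5, −78 to 0 °C; aq NH4Cl; chromatography
Reagents that add atoms: none
Why: Bromine–lithium exchange and transmetalation give an organocerium reagent, which adds to hindered, enolisable ketones without deprotonating them (1,2-addition). The carbinol stereocentre is set by attack anti to methyl and syn to vinyl on the neighbouring quaternary carbon; this bias is weak, so both epimers are expected and the cis-dialkenyl carbinol is isolated by chromatography.

Step 4
Reactants: 9 rac-(1S,2R)-2-ethenyl-2-methyl-1-[3-(trimethylsilyl)prop-1-en-2-yl]cyclopentan-1-ol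
Product: 12 (1Z,5E)-6-methyl-2-[(trimethylsilyl)methyl]cyclonona-1,5-dien-1-yl trifluoromethanesulfonate, via potassium alkoxide 10 (not isolated), via potassium enolate 11 (not isolated)
Conditions: KH, 18-crown-6, THF, 0 °C to rt; then PhNTf2, −78 to 0 °C
Reagents that add atoms: N-phenylbis(trifluoromethanesulfonimide), O=S(=O)(N(c1ccccc1)S(=O)(=O)C(F)(F)F)C(F)(F)F
Why: KH with 18-crown-6 gives the dissociated alkoxide 10, whose charge weakens the C5–C9 bond so that the [3,3] shift runs near room temperature; this is the anionic oxy-Cope rearrangement of a 1,2-dialkenylcycloalkanol, a known four-atom ring expansion. The nine-membered ring is not closed end to end: C2–C3 forms inside a six-membered chair while C5–C9 of the cyclopentane breaks, so the mode of closure is ring expansion. No sp3 stereocentre is formed, the two stereocentres of racemic 9 disappear, and what the step sets is alkene geometry. In the chair open to the cis-dialkenyl isomer the oxyanion and C6 are equatorial while C8 and the C5 methyl are axial, which gives the ring-trans (E) C4=C5 bond and the ring-cis C1=C9 enolate. The other chair would put the tetrasubstituted enolate trans in the ring, and the boat would give the all-cis diene, so the E selectivity rests on the chair preference of the cis isomer. Enolate 11 is formed only towards C1 because it is the product of the shift and not of a deprotonation, and PhNTf2 sulfonylates it on oxygen in the same flask, which fixes OTf on C9. The allylsilane is inert to KH, and a 1,4-shift of silicon from carbon to oxygen in 10 is the side reaction to watch. Triflate 12 is a (Z,E)-cyclonona-1,5-diene and is kept at or below room temperature to avoid thermal Cope contraction.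

Step 5
Reactants: 12 (1Z,5E)-6-methyl-2-[(trimethylsilyl)methyl]cyclonona-1,5-dien-1-yl trifluoromethanesulfonate
Product: 13 methyl (1Z,5E)-6-methyl-2-[(trimethylsilyl)methyl]cyclonona-1,5-diene-1-carboxylate
Conditions: CO (1 atm), Pd(PPh3)4 (cat.), Et3N, MeOH, DMF, 40 °C
Reagents that add atoms: carbon monoxide, [C-]#[O+]; methanol, CO
Why: Palladium-catalysed alkoxycarbonylation of an enol triflate (oxidative addition, CO insertion, methanolysis of the acylpalladium species) puts C10 on C9 with retention of the alkene geometry; the allylsilane and the E alkene are spectators at this temperature.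

Step 6
Reactants: 13 methyl (1Z,5E)-6-methyl-2-[(trimethylsilyl)methyl]cyclonona-1,5-diene-1-carboxylate
Product: 15 rac-methyl (5E)-6-methyl-2-methylidenecyclonon-5-ene-1-carboxylate, via tetrabutylammonium dienolate 14 (not isolated)
Conditions: Bu4NF·3H2O, THF, 0 °C
Reagents that add atoms: none
Why: Fluoride attacks silicon of the γ-silyl enoate and releases the ester dienolate (vinylogous desilylation), which water protonates kinetically at the α-carbon C9. One step thus gives the exocyclic methylene on C1 and the C9 hydrogen; C9 is formed racemic and is erased again in step 7.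

Step 7
Reactants: 15 rac-methyl (5E)-6-methyl-2-methylidenecyclonon-5-ene-1-carboxylate
Product: 18 methyl (1E,5E)-5-methyl-9-methylidenecyclonona-1,5-diene-1-carboxylate (ring carbons cis across C8=C9), via lithium enolate 16 (not isolated), via sulfilimine 17 (not isolated)
Conditions: LiN(i-Pr)2, THF, −78 °C; then PhS(Cl)=N-t-Bu, −78 to 0 °C
Reagents that add atoms: none
Why: One-flask dehydrogenation of an ester enolate with N-tert-butylbenzenesulfinimidoyl chloride: C9 attacks sulfur, and the nitrogen of the resulting tetravalent-sulfur sulfilimine removes a C8 hydrogen through a five-membered syn transition state well below room temperature. C8 is the only β-carbon with hydrogens, and the ring allows only the ring-cis C8=C9 bond. This is used in place of an α-sulfinyl ester thermolysis because that sulfoxide would be allylic (open to a [2,3] shift onto the methylene carbon) and because heat would expose 18, a (Z,E)-cyclonona-1,5-diene, to Cope contraction.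

Step 8
Reactants: 19 2-methylbut-3-yn-2-ol
Product: 20 triethyl[(2-methylbut-3-yn-2-yl)oxy]silane
Conditions: TESCl, imidazole, DMAP (cat.), DMF, rt
Reagents that add atoms: chlorotriethylsilane, CC[Si](Cl)(CC)CC
Why: Silylation of the tertiary propargylic alcohol; the triethylsilyl ether survives the organometallic steps and comes off later with buffered fluoride.

Step 9
Reactants: 20 triethyl[(2-methylbut-3-yn-2-yl)oxy]silane
Product: 22 triethyl{[(3E)-4-iodo-2-methylbut-3-en-2-yl]oxy}silane, via alkenylzirconocene chloride 21 (not isolated)
Conditions: Cp2Zr(H)Cl, THF, rt; then I2, 0 °C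
Reagents that add atoms: iodine, II
Why: Hydrozirconation of the terminal alkyne is a syn addition with zirconium on the terminal carbon, and iodinolysis proceeds with retention, which gives the E iodide (the future Cc=Cd bond).

Step 10
Reactants: 22 triethyl{[(3E)-4-iodo-2-methylbut-3-en-2-yl]oxy}silane; 23 prop-2-yn-1-ol
Product: 24 (4E)-6-methyl-6-[(triethylsilyl)oxy]hept-4-en-2-yn-1-ol
Conditions: PdCl2(PPh3)2 (cat.), CuI (cat.), Et3N, THF, rt
Reagents that add atoms: none
Why: Sonogashira coupling joins the alkyne carbon to Cc with retention of the E geometry; the free propargylic hydroxyl is tolerated and is needed as the directing group of step 11.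

Step 11
Reactants: 24 (4E)-6-methyl-6-[(triethylsilyl)oxy]hept-4-en-2-yn-1-ol
Product: 26 (2E,4E)-2-iodo-6-methyl-6-[(triethylsilyl)oxy]hepta-2,4-dien-1-ol, via alkenylstannane 25 (not isolated)
Conditions: Bu3SnH, PdCl2(PPh3)2 (cat.), THF, 0 °C; then I2, CH2Cl2, 0 °C, dark
Reagents that add atoms: iodine, II
Why: Palladium-catalysed hydrostannation is a syn addition that, with 3-substituted prop-2-yn-1-ols, places tin on the carbon next to CH2OH; iododestannylation then occurs with retention. Iodine on Ca therefore ends cis to the Cb hydrogen and trans to Cc, the geometry the target needs.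

Step 12
Reactants: 26 (2E,4E)-2-iodo-6-methyl-6-[(triethylsilyl)oxy]hepta-2,4-dien-1-ol
Product: 27 tert-butyl{[(2E,4E)-2-iodo-6-methyl-6-[(triethylsilyl)oxy]hepta-2,4-dien-1-yl]oxy}dimethylsilane
Conditions: TBSCl, imidazole, CH2Cl2, 0 °C to rt
Reagents that add atoms: tert-butylchlorodimethylsilane, CC(C)(C)[Si](C)(C)Cl
Why: Silylation of the primary allylic alcohol; the bulky silyl ether resists migration of silicon to the neighbouring alkenyl anion in step 13.

Step 13
Reactants: 18 methyl (1E,5E)-5-methyl-9-methylidenecyclonona-1,5-diene-1-carboxylate; 27 tert-butyl{[(2E,4E)-2-iodo-6-methyl-6-[(triethylsilyl)oxy]hepta-2,4-dien-1-yl]oxy}dimethylsilane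
Product: 31 methyl (2S,5E)-2-[(2Z,4E)-1-[(tert-butyldimethylsilyl)oxy]-6-methyl-6-[(triethylsilyl)oxy]hepta-2,4-dien-2-yl]-5-methyl-9-methylidenecyclonon-5-ene-1-carboxylate as the mixture of epimers at ring carbon C9, via dienyllithium 28 (not isolated), via dienylmagnesium bromide 29 (not isolated), via bromomagnesium enolate 30 (not isolated)
Conditions: 27, t-BuLi (2 equiv), Et2O, −78 °C; MgBr2·OEt2, −78 to −20 °C; slow addition to 18, CuI (cat.), Tol-BINAP (enantiomer giving the 8S adduct 31), t-BuOMe, −20 °C; MeOH, −78 °C
Reagents that add atoms: none
Why: Proposed new method: asymmetric copper-catalysed 1,4-addition of a 2-dienylmagnesium bromide to a cyclic α-branched enoate has not been shown; the closest known reaction type is the CuI/Tol-BINAP-catalysed enantioselective conjugate addition of Grignard reagents to β-substituted methyl enoates, and mechanistically the bisphosphine-bound dienylcopper should π-complex C8=C9 (the only electrophilic alkene, because the ring twists the C1 methylene out of conjugation), add oxidatively at C8 to a trivalent copper species and eliminate reductively to form C8–Ca with retention of the Ca=Cb geometry (descriptor 2E in 27, 2Z in 31, same geometry). The ligand chooses the face at C8 (8S); because the planar-chiral ring conformers of 18 interconvert by passage of the E alkene through the ring, the addition is run at −20 °C with slow addition of 29 so that this flip stays faster than C–C bond formation. The MeOH quench protonates enolate 30 at C9 without reliable control (attack anti to the new C8 substituent gives the cis ester), so 31 is carried on as the C9 epimer mixture.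

Step 14
Reactants: 31 methyl (2S,5E)-2-[(2Z,4E)-1-[(tert-butyldimethylsilyl)oxy]-6-methyl-6-[(triethylsilyl)oxy]hepta-2,4-dien-2-yl]-5-methyl-9-methylidenecyclonon-5-ene-1-carboxylate (C9 epimers)
Product: 32 methyl (1R,2S,5E)-2-[(2Z,4E)-1-[(tert-butyldimethylsilyl)oxy]-6-methyl-6-[(triethylsilyl)oxy]hepta-2,4-dien-2-yl]-5-methyl-9-methylidenecyclonon-5-ene-1-carboxylate
Conditions: 1,5,7-triazabicyclo[4.4.0]dec-5-ene (cat.), toluene, rt
Reagents that add atoms: none
Why: Base-mediated epimerisation through the ester enolate: the C9 hydrogen (α to the ester and allylic) is removed reversibly and returned at C9, so C9 is set under thermodynamic control in favour of the trans ester, in which both large groups can lie outside the ring; C8 is untouched. Kinetic reprotonation at the α-carbon keeps the methylene exocyclic, and any cis ester left at equilibrium is separated and resubmitted.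

Step 15
Reactants: 32 methyl (1R,2S,5E)-2-[(2Z,4E)-1-[(tert-butyldimethylsilyl)oxy]-6-methyl-6-[(triethylsilyl)oxy]hepta-2,4-dien-2-yl]-5-methyl-9-methylidenecyclonon-5-ene-1-carboxylate
Product: 33 methyl (1R,2S,5E)-2-[(2Z,4E)-1,6-dihydroxy-6-methylhepta-2,4-dien-2-yl]-5-methyl-9-methylidenecyclonon-5-ene-1-carboxylate
Conditions: HF·pyridine, pyridine, THF, 0 °C to rt
Reagents that add atoms: none
Why: Buffered fluoride cleaves both Si–O bonds (desilylation) without a basic alkoxide, which would epimerise C9 or lactonise onto C10, and without enough acidity to ionise the dienyl carbinol; the diol is acetylated at once.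

Step 16
Reactants: 33 methyl (1R,2S,5E)-2-[(2Z,4E)-1,6-dihydroxy-6-methylhepta-2,4-dien-2-yl]-5-methyl-9-methylidenecyclonon-5-ene-1-carboxylate
Product: 34 methyl (1R,2S,5E)-2-[(2Z,4E)-1-(acetyloxy)-6-hydroxy-6-methylhepta-2,4-dien-2-yl]-5-methyl-9-methylidenecyclonon-5-ene-1-carboxylate
Conditions: Ac2O, pyridine, CH2Cl2, 0 °C
Reagents that add atoms: acetic anhydride, CC(=O)OC(C)=O
Why: Chemoselective acetylation: without an acyl-transfer catalyst the primary allylic hydroxyl is acylated while the tertiary hydroxyl stays free, and pyridine is too weak a base to touch C9.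

## Compound list

1 | 2-methylcyclopentan-1-one | CC1CCCC1=O | starting material
2 | trimethyl[(2-methylcyclopent-1-en-1-yl)oxy]silane | CC1=C(O[Si](C)(C)C)CCC1 | intermediate
3 | bromoethene (vinyl bromide) | C=CBr | starting material
4 | lithium 2-methylcyclopent-1-en-1-olate | CC1=C([O-])CCC1.[Li+] | intermediate
5 | rac-2-ethenyl-2-methylcyclopentan-1-one | C=CC1(C)CCCC1=O | intermediate
6 | (2-bromoprop-2-en-1-yl)trimethylsilane | C=C(Br)C[Si](C)(C)C | starting material
7 | [3-(trimethylsilyl)prop-1-en-2-yl]lithium | [Li]C(=C)C[Si](C)(C)C | intermediate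
8 | dichloro[3-(trimethylsilyl)prop-1-en-2-yl]cerium | C=C(C[Si](C)(C)C)[Ce](Cl)Cl | intermediate
9 | rac-(1S,2R)-2-ethenyl-2-methyl-1-[3-(trimethylsilyl)prop-1-en-2-yl]cyclopentan-1-ol (alkenyl groups cis) | C=C[C@@]1(C)CCC[C@@]1(O)C(=C)C[Si](C)(C)C | intermediate
10 | potassium rac-(1S,2R)-2-ethenyl-2-methyl-1-[3-(trimethylsilyl)prop-1-en-2-yl]cyclopentan-1-olate | C=C[C@@]1(C)CCC[C@@]1([O-])C(=C)C[Si](C)(C)C.[K+] | intermediate
11 | potassium (1Z,5E)-6-methyl-2-[(trimethylsilyl)methyl]cyclonona-1,5-dien-1-olate | C[Si](C)(C)C/C1=C(\[O-])CCC/C(C)=C/CC1.[K+] | intermediate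
12 | (1Z,5E)-6-methyl-2-[(trimethylsilyl)methyl]cyclonona-1,5-dien-1-yl trifluoromethanesulfonate | C[Si](C)(C)C/C1=C(\OS(=O)(=O)C(F)(F)F)CCC/C(C)=C/CC1 | intermediate
13 | methyl (1Z,5E)-6-methyl-2-[(trimethylsilyl)methyl]cyclonona-1,5-diene-1-carboxylate | C[Si](C)(C)C/C1=C(\C(=O)OC)CCC/C(C)=C/CC1 | intermediate
14 | tetrabutylammonium dienolate of methyl (5E)-6-methyl-2-methylidenecyclonon-5-ene-1-carboxylate | C=C1CC/C=C(\C)CCCC1=C([O-])OC.CCCC[N+](CCCC)(CCCC)CCCC | intermediate
15 | rac-methyl (5E)-6-methyl-2-methylidenecyclonon-5-ene-1-carboxylate | C=C1CC/C=C(\C)CCCC1C(=O)OC | intermediate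
16 | lithium enolate of 15 | C=C1CC/C=C(\C)CCCC1=C([O-])OC.[Li+] | intermediate
17 | methyl (5E)-1-(N-tert-butyl-S-phenylsulfinimidoyl)-6-methyl-2-methylidenecyclonon-5-ene-1-carboxylate | C=C1CC/C=C(\C)CCCC1(C(=O)OC)S(=NC(C)(C)C)c1ccccc1 | intermediate
18 | methyl (1E,5E)-5-methyl-9-methylidenecyclonona-1,5-diene-1-carboxylate (ring carbons cis across the 1,2-alkene) | C=C1CC/C=C(\C)CC/C=C1/C(=O)OC | intermediate
19 | 2-methylbut-3-yn-2-ol | CC(C)(O)C#C | starting material
20 | triethyl[(2-methylbut-3-yn-2-yl)oxy]silane | CC[Si](CC)(CC)OC(C)(C)C#C | intermediate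
21 | chlorobis(cyclopentadienyl)[(1E)-3-methyl-3-(triethylsilyloxy)but-1-en-1-yl]zirconium (cyclopentadienyl rings written σ-bonded in the SMILES) | CC[Si](CC)(CC)OC(C)(C)/C=C/[Zr](Cl)(C1C=CC=C1)C1C=CC=C1 | intermediate
22 | triethyl{[(3E)-4-iodo-2-methylbut-3-en-2-yl]oxy}silane | CC[Si](CC)(CC)OC(C)(C)/C=C/I | intermediate
23 | prop-2-yn-1-ol | OCC#C | starting material
24 | (4E)-6-methyl-6-[(triethylsilyl)oxy]hept-4-en-2-yn-1-ol | OCC#C/C=C/C(C)(C)O[Si](CC)(CC)CC | intermediate
25 | (2E,4E)-6-methyl-2-(tributylstannyl)-6-[(triethylsilyl)oxy]hepta-2,4-dien-1-ol | CCCC[Sn](CCCC)(CCCC)/C(=C/C=C/C(C)(C)O[Si](CC)(CC)CC)CO | intermediate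
26 | (2E,4E)-2-iodo-6-methyl-6-[(triethylsilyl)oxy]hepta-2,4-dien-1-ol | I/C(=C/C=C/C(C)(C)O[Si](CC)(CC)CC)CO | intermediate
27 | tert-butyl{[(2E,4E)-2-iodo-6-methyl-6-[(triethylsilyl)oxy]hepta-2,4-dien-1-yl]oxy}dimethylsilane | I/C(=C/C=C/C(C)(C)O[Si](CC)(CC)CC)CO[Si](C)(C)C(C)(C)C | intermediate
28 | [(2Z,4E)-1-[(tert-butyldimethylsilyl)oxy]-6-methyl-6-[(triethylsilyl)oxy]hepta-2,4-dien-2-yl]lithium (lithium trans to Cc) | [Li]/C(=C/C=C/C(C)(C)O[Si](CC)(CC)CC)CO[Si](C)(C)C(C)(C)C | intermediate
29 | [(2E,4E)-1-[(tert-butyldimethylsilyl)oxy]-6-methyl-6-[(triethylsilyl)oxy]hepta-2,4-dien-2-yl]magnesium bromide (magnesium trans to Cc) | Br[Mg]/C(=C/C=C/C(C)(C)O[Si](CC)(CC)CC)CO[Si](C)(C)C(C)(C)C | intermediate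
30 | bromomagnesium enolate of 31 (8S) | C=C1CC/C=C(\C)CC[C@H](/C(=C/C=C/C(C)(C)O[Si](CC)(CC)CC)CO[Si](C)(C)C(C)(C)C)C1=C(OC)O[Mg]Br | intermediate
31 | methyl (2S,5E)-2-[(2Z,4E)-1-[(tert-butyldimethylsilyl)oxy]-6-methyl-6-[(triethylsilyl)oxy]hepta-2,4-dien-2-yl]-5-methyl-9-methylidenecyclonon-5-ene-1-carboxylate, mixture of epimers at ring carbon C9 | C=C1CC/C=C(\C)CC[C@H](/C(=C/C=C/C(C)(C)O[Si](CC)(CC)CC)CO[Si](C)(C)C(C)(C)C)C1C(=O)OC | intermediate
32 | methyl (1R,2S,5E)-2-[(2Z,4E)-1-[(tert-butyldimethylsilyl)oxy]-6-methyl-6-[(triethylsilyl)oxy]hepta-2,4-dien-2-yl]-5-methyl-9-methylidenecyclonon-5-ene-1-carboxylate | C=C1CC/C=C(\C)CC[C@H](/C(=C/C=C/C(C)(C)O[Si](CC)(CC)CC)CO[Si](C)(C)C(C)(C)C)[C@H]1C(=O)OC | intermediate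
33 | methyl (1R,2S,5E)-2-[(2Z,4E)-1,6-dihydroxy-6-methylhepta-2,4-dien-2-yl]-5-methyl-9-methylidenecyclonon-5-ene-1-carboxylate | C=C1CC/C=C(\C)CC[C@H](/C(=C/C=C/C(C)(C)O)CO)[C@H]1C(=O)OC | intermediate
34 | methyl (1R,2S,5E)-2-[(2Z,4E)-1-(acetyloxy)-6-hydroxy-6-methylhepta-2,4-dien-2-yl]-5-methyl-9-methylidenecyclonon-5-ene-1-carboxylate | C=C1CC/C=C(\C)CC[C@H](/C(=C/C=C/C(C)(C)O)COC(C)=O)[C@H]1C(=O)OC | target

## Step count and least certain steps

Total: 16 steps. Longest linear sequence: 11 steps (steps 1–7 and 13–16, from 1). The side-chain branch is steps 8–12 (5 steps from 19) and joins at step 13.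

**Step 13 (carries the new-method label).** Most likely failure: too low a rate or enantioface selectivity, because a hindered trisubstituted alkenyl Grignard reagent meets an α-branched enoate. Uncatalysed addition can erode selectivity, and ligand control is lost if the ring flip of 18 is not faster than the addition. The C9 outcome of the quench is not the concern here, since step 14 corrects it and leftover cis ester is recycled. The fallback is known chemistry, the auxiliary-controlled 1,4-addition of an organomagnesium reagent to an N-enoyl sultam with protonation of the chelated enolate. Setting out from 18, saponification (LiOH, THF/H2O) gives (1E,5E)-5-methyl-9-methylidenecyclonona-1,5-diene-1-carboxylic acid F1. (COCl)2 with catalytic DMF gives the acid chloride F2, and the sodium salt of bornane-10,2-sultam (using the enantiomer that leads to the 8S adduct) gives the N-enoyl sultam F3. Grignard reagent 29 with catalytic CuBr·SMe2 at 0 °C adds to C8 under control of the auxiliary, and protonation gives the sultam adduct F4. LiOH/H2O2 removes the auxiliary to the acid F5, and TMSCHN2 gives 31, where the route is rejoined at step 14.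

**Step 4 (key step).** Most likely failure: leakage through the boat or through the chair with an axial oxyanion, because the strain of the E-cyclononene is already felt in the wanted chair; C4=C5 then forms Z. Stepwise fragmentation and recombination (a 1,3-shift to a seven-membered ring) and migration of silicon to the alkoxide are lesser risks. The fallback corrects the geometry after the ring expansion instead of in it. From 9, the same operation then gives the (1Z,5Z)-triflate F6. Steps 5 and 6 applied to it give the (1Z,5Z)-ester F7 and then methyl (5Z)-6-methyl-2-methylidenecyclonon-5-ene-1-carboxylate F8. Sensitised photoisomerisation of F8 (methyl benzoate, 254 nm, flow) with continuous capture of the E cycloalkene on AgNO3-impregnated silica and release with aqueous NH3 gives 15.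

**Step 7.** Most likely failure: a [2,3] shift of the allylic sulfilimine 17 onto the methylene carbon outrunning the syn elimination, or attack of the enolate through its γ-carbon; both divert material from C8=C9. Fallback: from 15 through enolate 16, hydroxylation with 2-(phenylsulfonyl)-3-phenyloxaziridine gives methyl (5E)-1-hydroxy-6-methyl-2-methylidenecyclonon-5-ene-1-carboxylate F9. Dehydration with (methoxycarbonylsulfamoyl)triethylammonium hydroxide inner salt (benzene, 50 °C), a syn elimination that can only go towards C8, gives 18.

**Step 3.** Most likely failure: poor facial selectivity, because methyl and vinyl on the neighbouring quaternary carbon are close in size, so the cis-dialkenyl carbinol may be the minor epimer. Fallback: from enolate 4, electrophilic ethynylation with 1-[(trimethylsilyl)ethynyl]-1,2-benziodoxol-3(1H)-one and Bu4NF gives 2-ethynyl-2-methylcyclopentan-1-one F10. The rod-shaped ethynyl group is far smaller than methyl, so reagent 8 should add syn to it and give the cis carbinol rac-(1S,2R)-2-ethynyl-2-methyl-1-[3-(trimethylsilyl)prop-1-en-2-yl]cyclopentan-1-ol F11. Semihydrogenation (H2, Pd/CaCO3 poisoned with Pb(OAc)2, quinoline) gives 9.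

**Step 11.** Most likely failure: erosion of regioselectivity in the hydrostannation, the conjugated alkenyl group drawing tin to Cb against the directing effect of CH2OH; iodine-induced E/Z isomerisation of the diene is a second risk. Fallback: from 22, Sonogashira coupling with methyl propiolate (K2CO3 as base, no amine) gives methyl (4E)-6-methyl-6-[(triethylsilyl)oxy]hept-4-en-2-ynoate F12. Palladium-catalysed hydrostannation, in which the ester polarises the alkyne and places tin α to the carbonyl by syn addition, gives the stannyl dienoate F13. I2 gives methyl (2E,4E)-2-iodo-6-methyl-6-[(triethylsilyl)oxy]hepta-2,4-dienoate F14, and i-Bu2AlH at −78 °C reduces the ester to 26.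

**Step 2.** Most likely failure: loss of regiochemical integrity by proton exchange between enolate 4 and product 5, which leads to vinylation at the methylene carbon and to double vinylation. Fallback: from 4, conjugate addition to phenyl vinyl sulfoxide gives 2-methyl-2-[2-(phenylsulfinyl)ethyl]cyclopentan-1-one F15. Thermolysis (toluene, 110 °C, CaCO3) expels the sulfenic acid by syn elimination and gives 5.

## Further compounds

F1 | step 13 | (1E,5E)-5-methyl-9-methylidenecyclonona-1,5-diene-1-carboxylic acid | C=C1CC/C=C(\C)CC/C=C1/C(=O)O
F2 | step 13 | (1E,5E)-5-methyl-9-methylidenecyclonona-1,5-diene-1-carbonyl chloride | C=C1CC/C=C(\C)CC/C=C1/C(=O)Cl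
F3 | step 13 | N-[(1E,5E)-5-methyl-9-methylidenecyclonona-1,5-diene-1-carbonyl]bornane-10,2-sultam (one enantiomer; sultam stereocentres left unspecified in the SMILES of F3 and F4) | C=C1CC/C=C(\C)CC/C=C1/C(=O)N1C2CC3CCC2(CS1(=O)=O)C3(C)C
F4 | step 13 | N-acyl bornane-10,2-sultam of the 8S conjugate adduct (C9 as delivered by the auxiliary-controlled protonation) | C=C1CC/C=C(\C)CC[C@H](/C(=C/C=C/C(C)(C)O[Si](CC)(CC)CC)CO[Si](C)(C)C(C)(C)C)C1C(=O)N1C2CC3CCC2(CS1(=O)=O)C3(C)C
F5 | step 13 | (2S,5E)-2-[(2Z,4E)-1-[(tert-butyldimethylsilyl)oxy]-6-methyl-6-[(triethylsilyl)oxy]hepta-2,4-dien-2-yl]-5-methyl-9-methylidenecyclonon-5-ene-1-carboxylic acid (C9 as delivered) | C=C1CC/C=C(\C)CC[C@H](/C(=C/C=C/C(C)(C)O[Si](CC)(CC)CC)CO[Si](C)(C)C(C)(C)C)C1C(=O)O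
F6 | step 4 | (1Z,5Z)-6-methyl-2-[(trimethylsilyl)methyl]cyclonona-1,5-dien-1-yl trifluoromethanesulfonate | C[Si](C)(C)C/C1=C(\OS(=O)(=O)C(F)(F)F)CCC/C(C)=C\CC1
F7 | step 4 | methyl (1Z,5Z)-6-methyl-2-[(trimethylsilyl)methyl]cyclonona-1,5-diene-1-carboxylate | C[Si](C)(C)C/C1=C(\C(=O)OC)CCC/C(C)=C\CC1
F8 | step 4 | rac-methyl (5Z)-6-methyl-2-methylidenecyclonon-5-ene-1-carboxylate | C=C1CC/C=C(/C)CCCC1C(=O)OC
F9 | step 7 | rac-methyl (5E)-1-hydroxy-6-methyl-2-methylidenecyclonon-5-ene-1-carboxylate | C=C1CC/C=C(\C)CCCC1(O)C(=O)OC
F10 | step 3 | rac-2-ethynyl-2-methylcyclopentan-1-one | C#CC1(C)CCCC1=O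
F11 | step 3 | rac-(1S,2R)-2-ethynyl-2-methyl-1-[3-(trimethylsilyl)prop-1-en-2-yl]cyclopentan-1-ol (ethynyl and alkenyl cis) | C#C[C@@]1(C)CCC[C@@]1(O)C(=C)C[Si](C)(C)C
F12 | step 11 | methyl (4E)-6-methyl-6-[(triethylsilyl)oxy]hept-4-en-2-ynoate | COC(=O)C#C/C=C/C(C)(C)O[Si](CC)(CC)CC
F13 | step 11 | methyl (2E,4E)-6-methyl-2-(tributylstannyl)-6-[(triethylsilyl)oxy]hepta-2,4-dienoate | CCCC[Sn](CCCC)(CCCC)/C(=C/C=C/C(C)(C)O[Si](CC)(CC)CC)C(=O)OC
F14 | step 11 | methyl (2E,4E)-2-iodo-6-methyl-6-[(triethylsilyl)oxy]hepta-2,4-dienoate | I/C(=C/C=C/C(C)(C)O[Si](CC)(CC)CC)C(=O)OC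
F15 | step 2 | 2-methyl-2-[2-(phenylsulfinyl)ethyl]cyclopentan-1-one | CC1(CCS(=O)c2ccccc2)CCCC1=O
A1 | alternative 1 | methyl (6E)-2-(1-iodoethenyl)-6-methyl-9-oxo-3-[(2Z,4E)-1-[(tert-butyldimethylsilyl)oxy]-6-methyl-6-[(triethylsilyl)oxy]hepta-2,4-dien-2-yl]non-6-enoate, stereocentres as at C8 and C9 of the target | O=CC/C=C(\C)CC[C@H](/C(=C/C=C/C(C)(C)O[Si](CC)(CC)CC)CO[Si](C)(C)C(C)(C)C)[C@H](C(I)=C)C(=O)OC
A2 | alternative 1 | nine-membered C2 carbinol (one epimer at C2), methyl 8-hydroxy-5-methyl-9-methylidene-2-(bis-silylated dienyl)cyclonon-5-ene-1-carboxylate | C=C1[C@@H](O)C/C=C(\C)CC[C@H](/C(=C/C=C/C(C)(C)O[Si](CC)(CC)CC)CO[Si](C)(C)C(C)(C)C)[C@H]1C(=O)OC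
A3 | alternative 2 | (7E)-12-{[(tert-butyldimethylsilyl)oxy]methyl}-8-methyl-4-methylidene-13-[(1E)-3-methyl-3-(triethylsilyloxy)but-1-en-1-yl]-1-oxacyclotrideca-7,11-dien-2-one (C11=C12 geometry and C13 configuration to be chosen to fit the transition state) | O=C1CC(=C)CC/C=C(\C)CCC=C(CO[Si](C)(C)C(C)(C)C)C(/C=C/C(C)(C)O[Si](CC)(CC)CC)O1
A4 | alternative 2 | (1R,2S,5E)-2-[(2Z,4E)-1-[(tert-butyldimethylsilyl)oxy]-6-methyl-6-[(triethylsilyl)oxy]hepta-2,4-dien-2-yl]-5-methyl-9-methylidenecyclonon-5-ene-1-carboxylic acid | C=C1CC/C=C(\C)CC[C@H](/C(=C/C=C/C(C)(C)O[Si](CC)(CC)CC)CO[Si](C)(C)C(C)(C)C)[C@H]1C(=O)O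
A5 | alternative 3 | methyl (2Z,6E)-7-iodo-3-[(trimethylsilyl)methyl]-2-[1-ethenyl-2-(silyloxymethyl)dienyl]octa-2,6-dienoate, the open-chain triene with a vinyl group on C8 and the E iodide at C5 | C[Si](C)(C)C/C(CC/C=C(\C)I)=C(\C(=O)OC)[C@@H](/C(=C/C=C/C(C)(C)O[Si](CC)(CC)CC)CO[Si](C)(C)C(C)(C)C)C=C
A6 | alternative 3 | methyl (1Z,5E)-6-methyl-2-[(trimethylsilyl)methyl]-9-(bis-silylated dienyl)cyclonona-1,5-diene-1-carboxylate | C[Si](C)(C)C/C1=C(\C(=O)OC)[C@@H](/C(=C/C=C/C(C)(C)O[Si](CC)(CC)CC)CO[Si](C)(C)C(C)(C)C)CC/C(C)=C/CC1
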